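**Plan**

- Retrosynthesis: after removal of the three silyl ethers and the angelate, the C3 carbinol, the C4 hydroxymethyl group (C18) and the C1 methylene are traced back through a Δ1-3-ketone to the trans-fused bicyclic 1,3-dione 16 (carbonyls on C1 and C3).
- Dione 16 is cut at C2–C3 and at C5–C10 in one operation to the open-chain methyl ketone/enoate 14. Ring A consists of two three-carbon halves, C10–C1–C2 and C3–C4–C5: a temporary carbonyl on C1 makes both of its neighbours (C10 and C2) nucleophilic, and C5 and C3 are the β-carbon and the carboxyl carbon of an α-methyl enoate. Ring B (C5–C10) closes because C6–C9 tether the two halves.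
- 14 is cut at C8–C9 (conjugate addition) into enone 8, which already carries the whole C11–C16 side chain, and alkenylboronate 13 (C3–C8 and C17).
- Forward: butenolide coupling and reduction give the Z-butenediol unit and enone 8; 13 comes from pent-4-yn-1-ol; conjugate addition joins them; one base treatment closes ring B and then ring A; ring A is then corrected (C1 oxygen out, C18 in, C3 reduced), esterified and desilylated.
- Stereochemistry: C9 from the chiral rhodium catalyst; C5 and C10 from C9 in the chair Michael transition state; C4 from attack anti to the axial C20 methyl; C3 from axial hydride delivery; 13Z from the butenolide ring; angelate geometry from angelic acid.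

Key step: step 10

Remark: 4-bromofuran-2(5H)-one, acrolein diethyl acetal, pent-4-yn-1-ol, angelic acid, (R)-BINAP and both stabilised phosphoranes are taken as purchasable; atom numbers are labdane locants (ring A = C1–C5 and C10, ring B = C5–C10, C17 = exocyclic CH2 on C8, C18 = CH2OH and C19 = CH3 on C4, C20 = CH3 on C10, side chain C11–C16), the labdane names refer to the antipodal series fixed by the SMILES, and TBDPS = tert-butyldiphenylsilyl, TBS = tert-butyldimethylsilyl.

**Route**

Step 1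
Reactants: 1 acrolein diethyl acetal; 2 4-bromofuran-2(5H)-one
Product: 4 4-(3,3-diethoxypropyl)furan-2(5H)-one, via alkylborane 3 (not isolated)
Conditions: 9-BBN-H, THF, 0 °C to rt; then 2, Pd(dppf)Cl2 (5 mol %), AsPh3, Cs2CO3, DMF/H2O, rt
Reagents that add atoms: none
Why: 9-BBN-H adds anti-Markovnikov to the terminal alkene of 1 and the B-alkyl borane then undergoes Suzuki–Miyaura coupling with the β-bromobutenolide, a vinylogous acyl bromide that adds readily to zerovalent palladium, so the C12–C13 bond forms while the ring still fixes the later 13Z geometry.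

Step 2
Reactants: 4 4-(3,3-diethoxypropyl)furan-2(5H)-one
Product: 5 (Z)-2-(3,3-diethoxypropyl)but-2-ene-1,4-diol
Conditions: i-Bu2AlH (4 equiv), CH2Cl2, −78 to 0 °C; aq. potassium sodium tartrate
Reagents that add atoms: none
Why: 1,2-reduction of the butenolide through the lactol should give the ene-diol without touching the acetal, and because C15 and C16 were cis in the ring the diol is the Z isomer.

Step 3
Reactants: 5 (Z)-2-(3,3-diethoxypropyl)but-2-ene-1,4-diol
Product: 6 (Z)-1,4-bis(TBDPS-oxy)-2-(3,3-diethoxypropyl)but-2-ene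
Conditions: TBDPSCl (2.3 equiv), imidazole, DMF, rt
Reagents that add atoms: tert-butyl(chloro)diphenylsilane, CC(C)(C)[Si](Cl)(c1ccccc1)c1ccccc1
Why: standard silylation of two primary allylic alcohols, with TBDPS chosen because it should withstand the later alkoxide, hydride and mild-acid steps.

Step 4
Reactants: 6 (Z)-1,4-bis(TBDPS-oxy)-2-(3,3-diethoxypropyl)but-2-ene
Product: 7 (Z)-6-(TBDPS-oxy)-4-[(TBDPS-oxy)methyl]hex-4-enal
Conditions: PPTS (20 mol %), acetone/H2O (10:1), 50 °C
Reagents that add atoms: water, O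
Why: acid-catalysed acetal hydrolysis should free the aldehyde (C9) under conditions to which primary TBDPS ethers are stable.

Step 5
Reactants: 7 (Z)-6-(TBDPS-oxy)-4-[(TBDPS-oxy)methyl]hex-4-enal
Product: 8 (3E,7Z)-9-(TBDPS-oxy)-7-[(TBDPS-oxy)methyl]-3-methylnona-3,7-dien-2-one
Conditions: Ph3P=C(CH3)C(O)CH3 (1.5 equiv), toluene, 100 °C
Reagents that add atoms: 3-(triphenyl-λ5-phosphanylidene)butan-2-one, CC(=O)C(C)=P(c1ccccc1)(c1ccccc1)c1ccccc1
Why: Wittig olefination with the stabilised α-branched keto ylide should give the (E)-trisubstituted enone, which brings in C1, C2, C10 and C20 in one piece.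

Step 6
Reactants: 9 pent-4-yn-1-ol
Product: 11 ethyl (E)-2-methylhept-2-en-6-ynoate, via pent-4-ynal 10 (not isolated)
Conditions: PhI(OAc)2 (1.1 equiv), TEMPO (10 mol %), CH2Cl2, rt; then Ph3P=C(CH3)CO2Et, rt
Reagents that add atoms: ethyl 2-(triphenyl-λ5-phosphanylidene)propanoate, CCOC(=O)C(C)=P(c1ccccc1)(c1ccccc1)c1ccccc1
Why: the oxoammonium oxidation stops at the aldehyde and the volatile ynal is trapped in the same flask by the stabilised ylide (tandem oxidation–Wittig), which should give the (E)-α-methyl enoate.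

Step 7
Reactants: 11 ethyl (E)-2-methylhept-2-en-6-ynoate
Product: 12 ethyl (E)-6-iodo-2-methylhepta-2,6-dienoate
Conditions: NaI (1.5 equiv), Me3SiCl (1.5 equiv), H2O (0.75 equiv), MeCN, rt
Reagents that add atoms: sodium iodide, [Na+].[I-]
Why: HI generated in situ adds to the terminal alkyne in the Markovnikov sense (hydroiodination) to give the 2-iodo-1-alkene, while the electron-poor trisubstituted enoate should not react.

Step 8
Reactants: 12 ethyl (E)-6-iodo-2-methylhepta-2,6-dienoate
Product: 13 ethyl (E)-2-methyl-6-(4,4,5,5-tetramethyl-1,3,2-dioxaborolan-2-yl)hepta-2,6-dienoate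
Conditions: B2pin2 (1.1 equiv), PdCl2(PPh3)2 (3 mol %), PPh3, KOPh, toluene, 50 °C
Reagents that add atoms: bis(pinacolato)diboron, CC1(C)OB(OC1(C)C)B1OC(C)(C)C(C)(C)O1
Why: Miyaura borylation of the alkenyl iodide under weak-base conditions should keep the 1,1-disubstituted alkene in place and tolerate the ester.

Step 9
Reactants: 8 (3E,7Z)-9-(TBDPS-oxy)-7-[(TBDPS-oxy)methyl]-3-methylnona-3,7-dien-2-one; 13 ethyl (E)-2-methyl-6-(pinacolboryl)hepta-2,6-dienoate
Product: 14 ethyl (2E,7S,10Z)-12-(TBDPS-oxy)-10-[(TBDPS-oxy)methyl]-2-methyl-6-methylidene-7-(3-oxobutan-2-yl)dodeca-2,10-dienoate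
Conditions: [Rh(acac)(C2H4)2] (3 mol %), (R)-BINAP (3.6 mol %), K3PO4, dioxane/H2O (10:1), 60 °C
Reagents that add atoms: none
Why: Hayashi–Miyaura asymmetric 1,4-addition, in which the alkenyl group passes from boron to monovalent rhodium, the enone C=C inserts and water releases the ketone; the ligand should expose the Si face of C9 and so give 9S (sense assigned by analogy with additions to linear (E)-enones, the antipodal ligand being used if it proves opposite), the trisubstituted enoates are far less reactive than the enone, and C10 forms as an epimer mixture that does not matter.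

Step 10
Reactants: 14 ethyl (2E,7S,10Z)-12-(TBDPS-oxy)-10-[(TBDPS-oxy)methyl]-2-methyl-6-methylidene-7-(3-oxobutan-2-yl)dodeca-2,10-dienoate
Product: 16 15,16-bis(TBDPS-oxy)-18-norlabda-8(17),13Z-diene-1,3-dione (trans-fused), via Michael adduct 15 (not isolated)
Conditions: KOt-Bu (2.5 equiv), t-BuOH/THF (1:5), 0.01 M, 0 °C to rt; then 1 M HCl
Reagents that add atoms: none
Why: KOt-Bu reversibly enolises the methyl ketone; the more substituted C10 enolate adds to C5 of the (E)-α-methyl enoate (intramolecular Michael addition, ring B), the resulting ester enolate is reprotonated by t-BuOH, and the C2 enolate of the same ketone then attacks the C3 ester carbonyl (Claisen/Dieckmann-type condensation, ring A), the sequence being driven by irreversible deprotonation of the 1,3-dione at C2. The closest known reaction is the one-flask Michael–Claisen [3+3] synthesis of cyclohexane-1,3-diones from methyl ketones and acrylates, run here within one chain. Ring B closes in the 6-(enolexo)-exo-trig mode onto the enoate C=C and ring A in the 6-(enolexo)-exo-trig mode onto the ester C=O. C5 and C10 are set by C9: in the chair transition state the C9 side chain stands anti to the forming C5–C10 bond (least A(1,2) strain with the planar enolate) and the enoate arm on C5 is equatorial, which fixes C5; at C10 the bulkier, potassium-bridged enolate carbon C1 should take the equatorial site and the C20 methyl the axial one, which is the trans ring fusion, while C4 forms as a mixture that step 13 erases. The step needs C10 rather than C2 to attack first and trans rather than cis fusion: the C2 enolate can only close 8- or 10-membered rings and so returns to 14, and the trans fusion rests on the equatorial preference of the acyl group next to the equatorial C9 substituent.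

Step 11
Reactants: 16 15,16-bis(TBDPS-oxy)-18-norlabda-8(17),13Z-diene-1,3-dione
Product: 17 3-methoxy-15,16-bis(TBDPS-oxy)-18-norlabda-2,8(17),13Z-trien-1-one
Conditions: MeOH, CSA (10 mol %), 3 Å MS, 40 °C
Reagents that add atoms: methanol, CO
Why: acid-catalysed enol etherification of the cyclic 1,3-dione (vinylogous ester formation) should place the methoxy group on C3, the carbonyl carbon not flanked by the quaternary C10, as with 4,4-disubstituted cyclohexane-1,3-diones.

Step 12
Reactants: 17 3-methoxy-15,16-bis(TBDPS-oxy)-18-norlabda-2,8(17),13Z-trien-1-one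
Product: 19 15,16-bis(TBDPS-oxy)-18-norlabda-1,8(17),13Z-trien-3-one, via allylic alcohol 18 (not isolated)
Conditions: LiAlH4, Et2O, 0 °C; then 1 M HCl, THF, rt
Reagents that add atoms: water, O
Why: Stork–Danheiser transposition, in which hydride adds 1,2 to the C1 carbonyl and acid hydrolysis of the enol ether with loss of the C1 hydroxyl gives the Δ1-3-ketone, so the temporary C1 oxygen leaves as water and the C1=C2 alkene left behind blocks enolisation towards C2.

Step 13
Reactants: 19 15,16-bis(TBDPS-oxy)-18-norlabda-1,8(17),13Z-trien-3-one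
Product: 20 (4S)-18-hydroxy-15,16-bis(TBDPS-oxy)labda-1,8(17),13Z-trien-3-one
Conditions: LiN(i-Pr)2 (1.3 equiv), THF, −78 °C; CH2O (gas, from cracked paraformaldehyde), −78 °C; aq. NH4Cl
Reagents that add atoms: formaldehyde, C=O
Why: kinetic deprotonation can only occur at C4 (C2 is vinylic, C10 quaternary) and the cross-conjugated lithium enolate should take up formaldehyde (aldol addition) on the face anti to the axial C20 methyl, which puts the new CH2OH (C18) equatorial and trans to C20 and leaves the C19 methyl axial.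

Step 14
Reactants: 20 (4S)-18-hydroxy-15,16-bis(TBDPS-oxy)labda-1,8(17),13Z-trien-3-one
Product: 21 (4S)-18-(TBS-oxy)-15,16-bis(TBDPS-oxy)labda-1,8(17),13Z-trien-3-one
Conditions: TBSCl, imidazole, DMF, rt
Reagents that add atoms: tert-butyl(chloro)dimethylsilane, CC(C)(C)[Si](C)(C)Cl
Why: silylation of the neopentyl primary alcohol should prevent retro-aldol loss of formaldehyde and keeps O18 masked during the esterification.

Step 15
Reactants: 21 (4S)-18-(TBS-oxy)-15,16-bis(TBDPS-oxy)labda-1,8(17),13Z-trien-3-one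
Product: 22 (4S)-18-(TBS-oxy)-15,16-bis(TBDPS-oxy)labda-8(17),13Z-dien-3-one
Conditions: [(Ph3P)CuH]6 (0.4 equiv), wet toluene, rt; aq. NH4Cl
Reagents that add atoms: none
Why: the phosphine-stabilised copper hydride delivers hydride to C1 in a conjugate reduction that should be selective for the enone over the isolated 1,1-di- and trisubstituted alkenes.

Step 16
Reactants: 22 (4S)-18-(TBS-oxy)-15,16-bis(TBDPS-oxy)labda-8(17),13Z-dien-3-one
Product: 23 (3R,4S)-18-(TBS-oxy)-15,16-bis(TBDPS-oxy)labda-8(17),13Z-dien-3-ol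
Conditions: NaBH4, MeOH/THF, 0 °C
Reagents that add atoms: none
Why: borohydride should attack the C3 ketone along the axial trajectory, anti to the axial C19 and C20 methyls, to give the equatorial alcohol (3R), as with 4,4-disubstituted 3-oxo terpenoids.

Step 17
Reactants: 23 (3R,4S)-18-(TBS-oxy)-15,16-bis(TBDPS-oxy)labda-8(17),13Z-dien-3-ol
Product: 24 (3R,4S)-18-(TBS-oxy)-15,16-bis(TBDPS-oxy)labda-8(17),13Z-dien-3-yl (Z)-2-methylbut-2-enoate
Conditions: angelic acid, 2,4,6-trichlorobenzoyl chloride, Et3N, toluene, rt; then 23, 80 °C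
Reagents that add atoms: angelic acid, C/C=C(/C)C(O)=O
Why: Yamaguchi-type esterification through the mixed trichlorobenzoic angelic anhydride, run without a nucleophilic catalyst, should acylate the secondary alcohol while avoiding base-induced Z to E isomerisation of the angeloyl group.

Step 18
Reactants: 24 (3R,4S)-18-(TBS-oxy)-15,16-bis(TBDPS-oxy)labda-8(17),13Z-dien-3-yl (Z)-2-methylbut-2-enoate
Product: 25 (3R,4S,5S,9R,10S)-15,16,18-trihydroxylabda-8(17),13Z-dien-3-yl (Z)-2-methylbut-2-enoate (CNP0237954.1)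
Conditions: HF·pyridine, pyridine, THF, 0 °C to rt
Reagents that add atoms: none
Why: buffered fluoride should cleave the three silyl ethers under mildly acidic conditions in which neither acyl migration from O3 to O18 nor angelate isomerisation is expected.

**Compound list**

1 | 3,3-diethoxyprop-1-ene (acrolein diethyl acetal) | C=CC(OCC)OCC | starting material
2 | 4-bromofuran-2(5H)-one | BrC1=CC(=O)OC1 | starting material
3 | 9-(3,3-diethoxypropyl)-9-borabicyclo[3.3.1]nonane (not isolated) | CCOC(OCC)CCB1C2CCCC1CCC2 | intermediate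
4 | 4-(3,3-diethoxypropyl)furan-2(5H)-one | CCOC(OCC)CCC1=CC(=O)OC1 | intermediate
5 | (Z)-2-(3,3-diethoxypropyl)but-2-ene-1,4-diol | CCOC(OCC)CC/C(=C/CO)CO | intermediate
6 | (Z)-1,4-bis(tert-butyldiphenylsilyloxy)-2-(3,3-diethoxypropyl)but-2-ene | CCOC(OCC)CC/C(=C/CO[Si](c1ccccc1)(c1ccccc1)C(C)(C)C)CO[Si](c1ccccc1)(c1ccccc1)C(C)(C)C | intermediate
7 | (Z)-6-(tert-butyldiphenylsilyloxy)-4-[(tert-butyldiphenylsilyloxy)methyl]hex-4-enal | O=CCC/C(=C/CO[Si](c1ccccc1)(c1ccccc1)C(C)(C)C)CO[Si](c1ccccc1)(c1ccccc1)C(C)(C)C | intermediate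
8 | (3E,7Z)-9-(tert-butyldiphenylsilyloxy)-7-[(tert-butyldiphenylsilyloxy)methyl]-3-methylnona-3,7-dien-2-one | CC(=O)/C(C)=C/CC/C(=C/CO[Si](c1ccccc1)(c1ccccc1)C(C)(C)C)CO[Si](c1ccccc1)(c1ccccc1)C(C)(C)C | intermediate
9 | pent-4-yn-1-ol | C#CCCCO | starting material
10 | pent-4-ynal (not isolated) | C#CCCC=O | intermediate
11 | ethyl (E)-2-methylhept-2-en-6-ynoate | CCOC(=O)/C(C)=C/CCC#C | intermediate
12 | ethyl (E)-6-iodo-2-methylhepta-2,6-dienoate | CCOC(=O)/C(C)=C/CCC(I)=C | intermediate
13 | ethyl (E)-2-methyl-6-(4,4,5,5-tetramethyl-1,3,2-dioxaborolan-2-yl)hepta-2,6-dienoate | CCOC(=O)/C(C)=C/CCC(=C)B1OC(C)(C)C(C)(C)O1 | intermediate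
14 | ethyl (2E,7S,10Z)-12-(TBDPS-oxy)-10-[(TBDPS-oxy)methyl]-2-methyl-6-methylidene-7-(3-oxobutan-2-yl)dodeca-2,10-dienoate (9S in labdane locants, both C10 epimers) | CC(=O)C(C)[C@H](CC/C(=C/CO[Si](c1ccccc1)(c1ccccc1)C(C)(C)C)CO[Si](c1ccccc1)(c1ccccc1)C(C)(C)C)C(=C)CC/C=C(\C)C(=O)OCC | intermediate
15 | Michael adduct, ethyl 2-[2-acetyl-2-methyl-4-methylidene-3-(side chain)cyclohexyl]propanoate with C5, C9, C10 as in 25 (not isolated) | C=C1CC[C@H](C(C)C(=O)OCC)[C@@](C)(C(C)=O)[C@@H]1CC/C(=C/CO[Si](c3ccccc3)(c3ccccc3)C(C)(C)C)CO[Si](c3ccccc3)(c3ccccc3)C(C)(C)C | intermediate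
16 | 15,16-bis(TBDPS-oxy)-18-norlabda-8(17),13Z-diene-1,3-dione, trans-fused, C5, C9, C10 as in 25, C4 epimers | C=C1CC[C@@H]2C(C)C(=O)CC(=O)[C@@]2(C)[C@@H]1CC/C(=C/CO[Si](c3ccccc3)(c3ccccc3)C(C)(C)C)CO[Si](c3ccccc3)(c3ccccc3)C(C)(C)C | intermediate
17 | 3-methoxy-15,16-bis(TBDPS-oxy)-18-norlabda-2,8(17),13Z-trien-1-one | C=C1CC[C@@H]2C(C)C(OC)=CC(=O)[C@@]2(C)[C@@H]1CC/C(=C/CO[Si](c3ccccc3)(c3ccccc3)C(C)(C)C)CO[Si](c3ccccc3)(c3ccccc3)C(C)(C)C | intermediate
18 | 3-methoxy-15,16-bis(TBDPS-oxy)-18-norlabda-2,8(17),13Z-trien-1-ol (not isolated) | C=C1CC[C@@H]2C(C)C(OC)=CC(O)[C@@]2(C)[C@@H]1CC/C(=C/CO[Si](c3ccccc3)(c3ccccc3)C(C)(C)C)CO[Si](c3ccccc3)(c3ccccc3)C(C)(C)C | intermediate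
19 | 15,16-bis(TBDPS-oxy)-18-norlabda-1,8(17),13Z-trien-3-one | C=C1CC[C@@H]2C(C)C(=O)C=C[C@@]2(C)[C@@H]1CC/C(=C/CO[Si](c3ccccc3)(c3ccccc3)C(C)(C)C)CO[Si](c3ccccc3)(c3ccccc3)C(C)(C)C | intermediate
20 | (4S)-18-hydroxy-15,16-bis(TBDPS-oxy)labda-1,8(17),13Z-trien-3-one (CH2OH trans to C20) | C=C1CC[C@H]2[C@@](C)(C=CC(=O)[C@]2(C)CO)[C@@H]1CC/C(=C/CO[Si](c3ccccc3)(c3ccccc3)C(C)(C)C)CO[Si](c3ccccc3)(c3ccccc3)C(C)(C)C | intermediate
21 | (4S)-18-(TBS-oxy)-15,16-bis(TBDPS-oxy)labda-1,8(17),13Z-trien-3-one | C=C1CC[C@H]2[C@@](C)(C=CC(=O)[C@]2(C)CO[Si](C)(C)C(C)(C)C)[C@@H]1CC/C(=C/CO[Si](c3ccccc3)(c3ccccc3)C(C)(C)C)CO[Si](c3ccccc3)(c3ccccc3)C(C)(C)C | intermediate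
22 | (4S)-18-(TBS-oxy)-15,16-bis(TBDPS-oxy)labda-8(17),13Z-dien-3-one | C=C1CC[C@H]2[C@@](C)(CCC(=O)[C@]2(C)CO[Si](C)(C)C(C)(C)C)[C@@H]1CC/C(=C/CO[Si](c3ccccc3)(c3ccccc3)C(C)(C)C)CO[Si](c3ccccc3)(c3ccccc3)C(C)(C)C | intermediate
23 | (3R,4S)-18-(TBS-oxy)-15,16-bis(TBDPS-oxy)labda-8(17),13Z-dien-3-ol (equatorial OH) | C=C1CC[C@H]2[C@@](C)(CC[C@@H](O)[C@]2(C)CO[Si](C)(C)C(C)(C)C)[C@@H]1CC/C(=C/CO[Si](c3ccccc3)(c3ccccc3)C(C)(C)C)CO[Si](c3ccccc3)(c3ccccc3)C(C)(C)C | intermediate
24 | (3R,4S)-18-(TBS-oxy)-15,16-bis(TBDPS-oxy)labda-8(17),13Z-dien-3-yl (Z)-2-methylbut-2-enoate | C=C1CC[C@H]2[C@@](C)(CC[C@@H](OC(=O)/C(C)=C\C)[C@]2(C)CO[Si](C)(C)C(C)(C)C)[C@@H]1CC/C(=C/CO[Si](c3ccccc3)(c3ccccc3)C(C)(C)C)CO[Si](c3ccccc3)(c3ccccc3)C(C)(C)C | intermediate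
25 | (3R,4S,5S,9R,10S)-15,16,18-trihydroxylabda-8(17),13Z-dien-3-yl (Z)-2-methylbut-2-enoate (CNP0237954.1) | C=C1CC[C@H]2[C@@](C)(CC[C@@H](OC(=O)/C(C)=C\C)[C@]2(C)CO)[C@@H]1CC/C(=C/CO)CO | target

**Summary**

Total step count: 18. Longest linear sequence: 15 steps (steps 1–5, then 9–18); steps 6–8 form the second branch.

The three steps most likely to fail:

1. Step 9. The α-methyl group slows insertion of the enone into the alkenyl–rhodium bond, so protodeboronation of 13 may outrun addition and facial discrimination may erode. The fallback sets out from 7 (and uses 12) and returns at 14. Aldehyde 7 would be condensed under Horner–Wadsworth–Emmons conditions (LiCl, i-Pr2NEt, MeCN) with (R)-3-[(diethoxyphosphoryl)acetyl]-4-phenyloxazolidin-2-one to give the (E)-enoyl imide F1. Iodide 12 would be converted with i-PrMgCl·LiCl (THF, −40 °C) into the alkenylmagnesium chloride F2, which with CuBr·SMe2 should add to the chelated imide anti to the phenyl group to give the 9S conjugate adduct F3. NaN(SiMe3)2/MeI would then give the α-methyl imide F4, MeONHMe·HCl/AlMe3 the N-methoxy-N-methyl amide F5, and MeMgBr (THF, −20 °C) the ketone 14.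

2. Step 10. The ring fusion depends on whether the methyl or the acyl group on C10 sits axial in the Michael transition state, and base-induced deconjugation of the enoate competes. The fallback sets out from 14 and returns at 16, making the two bonds in two stages through a neutral, cyclic transition state. Ketone 14 would be condensed with benzylamine (4 Å MS, toluene) to the N-benzyl imine F6. On heating, its more substituted secondary enamine tautomer should add C10 to C5 in the aza-ene mode of the imine Michael reaction, with N–H passed to C4 inside a compact chair, to give the cyclised imine F7. Aqueous acetic acid would hydrolyse F7 to keto ester 15, now isolated, and NaOEt in EtOH would then close ring A by Claisen condensation to 16.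

3. Step 17. Acylation of the hindered C3 hydroxyl is slow, which gives the activated angeloyl unit time to isomerise from Z to E. The fallback sets out from 23 and returns at 24. Alcohol 23 would be esterified (DCC, DMAP) with 2-[bis(2,2,2-trifluoroethoxy)phosphoryl]propanoic acid to give the phosphonate ester F8. A Still–Gennari olefination with acetaldehyde (KN(SiMe3)2, 18-crown-6, THF, −78 °C) should then build the Z-trisubstituted alkene of 24 directly on the ester.

Further compounds

F1 | step 9 | (R)-3-[(2E,6Z)-8-(TBDPS-oxy)-6-[(TBDPS-oxy)methyl]octa-2,6-dienoyl]-4-phenyloxazolidin-2-one | O=C(/C=C/CC/C(=C/CO[Si](c1ccccc1)(c1ccccc1)C(C)(C)C)CO[Si](c1ccccc1)(c1ccccc1)C(C)(C)C)N1C(=O)OC[C@H]1c1ccccc1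
F2 | step 9 | chloro[(E)-7-ethoxy-6-methyl-7-oxohepta-1,5-dien-2-yl]magnesium | CCOC(=O)/C(C)=C/CCC(=C)[Mg]Cl
F3 | step 9 | 9S conjugate adduct, (R)-4-phenyloxazolidin-2-one imide of the C10-unsubstituted acid corresponding to 14 | O=C(C[C@H](CC/C(=C/CO[Si](c1ccccc1)(c1ccccc1)C(C)(C)C)CO[Si](c1ccccc1)(c1ccccc1)C(C)(C)C)C(=C)CC/C=C(\C)C(=O)OCC)N1C(=O)OC[C@H]1c1ccccc1
F4 | step 9 | C10-methylated imide | O=C(C(C)[C@H](CC/C(=C/CO[Si](c1ccccc1)(c1ccccc1)C(C)(C)C)CO[Si](c1ccccc1)(c1ccccc1)C(C)(C)C)C(=C)CC/C=C(\C)C(=O)OCC)N1C(=O)OC[C@H]1c1ccccc1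
F5 | step 9 | N-methoxy-N-methyl amide corresponding to 14 | CON(C)C(=O)C(C)[C@H](CC/C(=C/CO[Si](c1ccccc1)(c1ccccc1)C(C)(C)C)CO[Si](c1ccccc1)(c1ccccc1)C(C)(C)C)C(=C)CC/C=C(\C)C(=O)OCC
F6 | step 10 | N-benzyl imine of 14 | CC(=NCc1ccccc1)C(C)[C@H](CC/C(=C/CO[Si](c1ccccc1)(c1ccccc1)C(C)(C)C)CO[Si](c1ccccc1)(c1ccccc1)C(C)(C)C)C(=C)CC/C=C(\C)C(=O)OCC
F7 | step 10 | N-benzyl imine of Michael adduct 15 | C=C1CC[C@H](C(C)C(=O)OCC)[C@@](C)(C(C)=NCc2ccccc2)[C@@H]1CC/C(=C/CO[Si](c3ccccc3)(c3ccccc3)C(C)(C)C)CO[Si](c3ccccc3)(c3ccccc3)C(C)(C)C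
F8 | step 17 | 2-[bis(2,2,2-trifluoroethoxy)phosphoryl]propanoate of 23 | C=C1CC[C@H]2[C@@](C)(CC[C@@H](OC(=O)C(C)P(=O)(OCC(F)(F)F)OCC(F)(F)F)[C@]2(C)CO[Si](C)(C)C(C)(C)C)[C@@H]1CC/C(=C/CO[Si](c3ccccc3)(c3ccccc3)C(C)(C)C)CO[Si](c3ccccc3)(c3ccccc3)C(C)(C)C
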